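(Its constants are assumed; the flask was simulated.)

A small charge of second end groups, 0.0190 M against 0.020 M of first end groups, goes into each of four flasks, and I wanted to know how much of it reaches rings.

    first end groups + second end groups → links (k1 = 0.24 M⁻¹ min⁻¹, Ea1 = 72.0 kJ mol⁻¹)
    first end groups + second end groups → rings, rate k2*[first end groups] as long as [second end groups] is above zero (k2 = 0.0095 min⁻¹, Ea2 = 86.0 kJ mol⁻¹)
    2 second end groups → homo dimer (k3 = 0.91 M⁻¹ min⁻¹, Ea3 = 65.0 kJ mol⁻¹)
    first end groups + protic impurity → quenched substrate (k4 = 16 M⁻¹ min⁻¹, Ea4 = 66.0 kJ mol⁻¹)
    second end groups ⇌ dormant form (K5 = 24, k5 = 0.0019 min⁻¹, Ea5 = 94.0 kJ mol⁻¹, ΔH5 = −62.0 kJ mol⁻¹)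
    (constants at 25 °C)

| setting | ash | oak | cedar | elm |
|---|---|---|---|---|
| first end groups | 0.020 M (fed, over 2.5 d) | 0.020 M (fed, over 2.5 d) | 0.020 M | 0.020 M |
| second end groups | 0.0190 M | 0.0190 M | 0.0190 M | 0.0190 M (in portions, 2, over 2.5 d) |
| protic impurity | 0.400 mM | 0.400 mM | 0.400 mM | 0.400 mM |
| time | 3.0 d | 3.0 d | 3.0 d | 3.0 d |
| remark | the addition at −15 °C, then warmed to 25 °C; the feed brings no volume worth counting | all else is in the flask from the start; the feed brings no volume worth counting | everything together at the start | first portion at the start, last at 2.5 d |
| temperature |  | 25 °C | 25 °C | 25 °C |

- which flask leads in amount of rings, in percent of the first end groups charged ("all alike" within 1.5 percentage points) (ash / oak / cedar / elm / all alike)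
- how much rings is there at the end, in percent of the first end groups charged: ash
- how much rings is there at the end, in percent of the first end groups charged: oak
- how much rings is there at the end, in percent of the first end groups charged: cedar
- how much rings is there at the end, in percent of the first end groups charged: elm

- a step written with two of one species runs at k times the square of its concentration and takes two of it each time
- all constants are for 25 °C and move with temperature by the activation energies and enthalpies

I began with the balance of second end groups, the limiting reagent: what was charged equals what is free, plus links, rings, dormant form and twice the homo dimer. That caps rings at 95.0 % of the first end groups charged, a loose ceiling. The ring step takes second end groups at a rate set by first end groups, whatever their own level as long as it is above zero, while the dimer step goes with the square of that level. So I named the even level, the level of second end groups at which the dimer step uses them as fast as the ring step, 10.2 mM at 25 °C with first end groups as charged. The ring rate over the dimer rate is then the square of the even level over the present level.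

For cedar I followed the ring share of what is spent as the level falls from the charge to zero, weighing the share at the start, the middle level and zero in the usual way, with the middle counted 4 times. With first end groups held as charged and links and dormant form ignored, this gave an upper estimate of 10.7 mM, or 53.5 %. For the lower estimate I held first end groups at 8.93 mM, what remains after the quench and that upper estimate before anything goes to links, and counted links and dormant form as full losses of second end groups. This gave 6.91 mM, or 34.6 %, and there the hand stopped. Elm's first portion, 9.50 mM, starts below the even level, whereas cedar's charge starts above it; I did not reckon elm's last portion, but on this start I committed to elm ahead of cedar.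

The forecast gave ash 27 %, oak 14 %, cedar 41 % and elm 57 %, reasoning that “splitting the second end groups (elm) therefore wastes least”, which put its cedar figure inside my bracket.

The simulation gave ash 27.4 %, oak 10.6 %, cedar 46.7 % and elm 64.1 %, so elm led and cedar fell inside the bracket.

Cedar's charge began at 1.86 times the even level, and its homo dimer at 3.00 d stood at 0.00376 M, holding 39.6 % of the second end groups charged. In elm at 0.0303 d, the ring step used second end groups 950 times as fast as the dimer step, which puts the free level 30.8 times below the even level of that moment, and elm's homo dimer at 3.00 d stood at 0.00210 M, holding 22.1 % of its charge.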